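**Retrosynthetic overview**

1. The target is meso (mirror plane through the ring oxygen and the C3–C4 midpoint). C2 and C5 of the oxolane are both benzylic carbons para to a free phenolic OH of a syringyl ring, so each O–C(aryl) ring bond is the adduct of an oxygen nucleophile to a p-quinone methide. Disconnect O1–C2 (intramolecular oxa-1,6-addition) and O1–C5 (water) to reach a cis bis(quinone methide).
2. The bis(quinone methide) is released from a cyclobutane: a temporary C2–C5 bond, absent from the target, is broken by two-electron oxidation of one phenol and oxygen from water is inserted in its place.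
3. The cyclobutane comes from an intramolecular [2+2] photocycloaddition of a bis(sinapyl) di-tert-butylsilyl ether. The temporary seven-membered O–Si–O ring fixes C3/C4 cis, blocks both CH2OH groups and is removed last.
4. The monomer comes from sinapic acid by phenol acetylation and reduction of the acid to the allylic alcohol.
5. Ring order: seven-membered silylene ring and cyclobutane (steps 3 and 4), oxolane by oxidative ring expansion of the cyclobutane (step 6), silylene ring removed (step 7).

Key step: step 6

Remark: the target is meso, so chiral intermediates are racemic and one enantiomer is drawn; the aryl-bearing centres of 6 and 7 are drawn for the expected isomer and are erased in step 6.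

**Route**

Step 1
Reactants: 1 sinapic acid
Product: 2 (E)-4-acetoxy-3,5-dimethoxycinnamic acid
Conditions: Ac2O, pyridine, rt; aqueous work-up
Reagents that add atoms: acetic anhydride, CC(=O)OC(C)=O
Why: O-Acetylation of the phenol by the anhydride under pyridine catalysis, with any mixed anhydride at the carboxyl group hydrolysed on work-up; no stereocentre is formed.

Step 2
Reactants: 2 (E)-4-acetoxy-3,5-dimethoxycinnamic acid
Product: 4 (E)-4-acetoxy-3,5-dimethoxycinnamyl alcohol (4-O-acetylsinapyl alcohol), via acid chloride 3 (not isolated)
Conditions: SOCl2, cat. DMF, toluene, 70 °C; concentrate; NaBH4, EtOAc, rt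
Reagents that add atoms: thionyl chloride, O=S(Cl)Cl (supplies the chlorine of intermediate 3; nothing of it remains in 4)
Why: Acid chloride formation followed by chemoselective 1,2-reduction with NaBH4 in EtOAc is the established way to take 4-acetoxycinnamic acids to 4-acetoxycinnamyl alcohols with the E-alkene and the aryl acetate intact; no stereocentre is formed.

Step 3
Reactants: 4 (E)-4-acetoxy-3,5-dimethoxycinnamyl alcohol (2 equiv)
Product: 5 di-tert-butylbis[(E)-3-(4-acetoxy-3,5-dimethoxyphenyl)allyloxy]silane
Conditions: tBu2Si(OTf)2 (0.5 equiv), 2,6-lutidine, DMF, 0 °C → 40 °C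
Reagents that add atoms: di-tert-butylsilyl bis(trifluoromethanesulfonate), CC(C)(C)[Si](OS(=O)(=O)C(F)(F)F)(OS(=O)(=O)C(F)(F)F)C(C)(C)C
Why: Double O-silylation of a primary allylic alcohol by a silyl bis(triflate) (silaketal formation) should give the symmetrical tether, the aryl acetates being inert to the triflate and to 2,6-lutidine; no stereocentre is formed.

Step 4
Reactants: 5 di-tert-butylbis[(E)-3-(4-acetoxy-3,5-dimethoxyphenyl)allyloxy]silane
Product: 6 cis-fused 8,9-bis(4-acetoxy-3,5-dimethoxyphenyl)-4,4-di-tert-butyl-3,5-dioxa-4-silabicyclo[5.2.0]nonane (aryl groups cis to each other and trans to the neighbouring ring CH2; meso)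
Conditions: hν (Pyrex-filtered medium-pressure Hg lamp, λ > 290 nm), degassed MeCN (5 mM), rt
Reagents that add atoms: none
Why: In this intramolecular [2+2] photocycloaddition of a silicon-tethered bis(cinnamyl) ether, the five-atom C–O–Si–O–C tether and the gem-di-tert-butyl effect hold the two styrenes parallel so that bonding is head-to-head, and the seven-membered ring can only be cis-fused to the cyclobutane, which sets the cis relationship of the two CH2O-bearing carbons, while the aryl-bearing centres follow from suprafacial addition to the E,E-diene and are erased in step 6 in any case.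

Step 5
Reactants: 6 tethered cyclobutane bis(aryl acetate)
Product: 7 cis-fused 8,9-bis(4-hydroxy-3,5-dimethoxyphenyl)-4,4-di-tert-butyl-3,5-dioxa-4-silabicyclo[5.2.0]nonane
Conditions: pyrrolidine (6 equiv), THF, rt
Reagents that add atoms: none
Why: Aminolysis by pyrrolidine is selective for phenolic acetates and leaves the dialkoxysilane and all four stereocentres untouched.

Step 6
Reactants: 7 tethered cyclobutane bisphenol
Product: 10 cis-fused 8,10-bis(4-hydroxy-3,5-dimethoxyphenyl)-4,4-di-tert-butyl-3,5,9-trioxa-4-silabicyclo[5.3.0]decane (both aryl groups trans to the neighbouring ring CH2, cis to each other), via bis(quinone methide) 8 (not isolated), via hydroxy quinone methide 9 (not isolated)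
Conditions: PhI(OAc)2 (1.05 equiv, slow addition), HFIP–H2O (9:1), 0 °C → rt
Reagents that add atoms: water, O
Why: Proposed new method: ligand exchange of one syringyl phenol of 7 on PhI(OAc)2 and two-electron loss should give a phenoxenium-type ring whose para carbon carries a strained cyclobutane bond to a carbon bearing a second p-hydroxyaryl donor, so the bond between the two aryl-bearing carbons breaks in a push–pull (vinylogous Grob) fragmentation to the cis bis(quinone methide) 8, water adds to one quinone methide carbon (9), and the new benzylic hydroxyl closes the oxolane by 5-exo-trig oxa-1,6-addition to the second quinone methide. The closest known reaction types are the oxidation of p-alkylphenols to quinone methides by hypervalent (trivalent) iodine, the oxidative ring opening of donor-substituted arylcyclobutanes and arylcyclopropanes with nucleophile capture, and the water trapping of side-chain-coupled sinapyl bis(quinone methides) that gives 2,5-diaryloxolanes when the primary hydroxyls are blocked. The cis relationship of C3 and C4 is inherited from the cis ring fusion and is never touched; the two new benzylic centres are set by the cis-fused seven-membered silylene ring, which places both aryl groups on the convex face, trans to the neighbouring CH2O carbons, and by the reversibility of C–O ionisation para to a free phenol in HFIP containing the released AcOH, which should let a cis epimer drain to the trans,cis,trans isomer. The step needs three selectivities: cleavage of the bond flanked by both aryl groups rather than a bond to a CH2O-bearing carbon (only the former leaves a cation stabilised by the second hydroxyaryl group), a two-electron oxidant so that no benzylic radical can revert to two sinapyl units, and exclusion of the primary oxygens as nucleophiles, which the silylene tether secures.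

Step 7
Reactants: 10 silylene-bridged oxolane
Product: 11 [(2R,3S,4R,5S)-2,5-bis(4-hydroxy-3,5-dimethoxyphenyl)oxolane-3,4-diyl]dimethanol (meso; target)
Conditions: HF·pyridine, excess pyridine, THF, 0 °C → rt
Reagents that add atoms: none
Why: Fluoride-induced cleavage of both Si–O bonds (desilylation) is driven by Si–F bond formation, and pyridine buffering keeps the medium too weakly acidic to ionise the benzylic C–O bonds, so the four stereocentres should be retained.

**Compound list**

1 | sinapic acid | COc1cc(/C=C/C(=O)O)cc(OC)c1O | starting material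
2 | (E)-4-acetoxy-3,5-dimethoxycinnamic acid | COc1cc(/C=C/C(=O)O)cc(OC)c1OC(C)=O | intermediate
3 | (E)-4-acetoxy-3,5-dimethoxycinnamoyl chloride | COc1cc(/C=C/C(=O)Cl)cc(OC)c1OC(C)=O | intermediate
4 | (E)-4-acetoxy-3,5-dimethoxycinnamyl alcohol | COc1cc(/C=C/CO)cc(OC)c1OC(C)=O | intermediate
5 | di-tert-butylbis[(E)-3-(4-acetoxy-3,5-dimethoxyphenyl)allyloxy]silane | CC(=O)Oc1c(OC)cc(/C=C/CO[Si](OC/C=C/c2cc(OC)c(OC(C)=O)c(OC)c2)(C(C)(C)C)C(C)(C)C)cc1OC | intermediate
6 | cis-fused 8,9-bis(4-acetoxy-3,5-dimethoxyphenyl)-4,4-di-tert-butyl-3,5-dioxa-4-silabicyclo[5.2.0]nonane | CC(=O)Oc1c(OC)cc(cc1OC)[C@@H]1[C@H](c2cc(OC)c(OC(C)=O)c(OC)c2)[C@H]2CO[Si](C(C)(C)C)(C(C)(C)C)OC[C@@H]12 | intermediate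
7 | cis-fused 8,9-bis(4-hydroxy-3,5-dimethoxyphenyl)-4,4-di-tert-butyl-3,5-dioxa-4-silabicyclo[5.2.0]nonane | COc1cc(cc(OC)c1O)[C@@H]1[C@H](c2cc(OC)c(O)c(OC)c2)[C@H]2CO[Si](C(C)(C)C)(C(C)(C)C)OC[C@@H]12 | intermediate
8 | cis-5,6-bis[(3,5-dimethoxy-4-oxocyclohexa-2,5-dien-1-ylidene)methyl]-2,2-di-tert-butyl-1,3,2-dioxasilepane | COC1=CC(=C[C@H]2CO[Si](C(C)(C)C)(C(C)(C)C)OC[C@H]2C=C2C=C(OC)C(=O)C(OC)=C2)C=C(OC)C1=O | intermediate
9 | mono-hydrate of 8 (one quinone methide, one 4-hydroxy-3,5-dimethoxyphenyl carbinol) | COC1=CC(=C[C@H]2CO[Si](C(C)(C)C)(C(C)(C)C)OC[C@H]2[C@@H](O)c2cc(OC)c(O)c(OC)c2)C=C(OC)C1=O | intermediate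
10 | cis-fused 8,10-bis(4-hydroxy-3,5-dimethoxyphenyl)-4,4-di-tert-butyl-3,5,9-trioxa-4-silabicyclo[5.3.0]decane | COc1cc([C@H]2O[C@@H](c3cc(OC)c(O)c(OC)c3)[C@@H]3CO[Si](C(C)(C)C)(C(C)(C)C)OC[C@H]23)cc(OC)c1O | intermediate
11 | [(2R,3S,4R,5S)-2,5-bis(4-hydroxy-3,5-dimethoxyphenyl)oxolane-3,4-diyl]dimethanol | COc1cc([C@H]2O[C@@H](c3cc(OC)c(O)c(OC)c3)[C@H](CO)[C@@H]2CO)cc(OC)c1O | target

**Step count and risks**

Total step count: 7. Longest linear sequence: 7 (steps 1 to 7 from sinapic acid).

Steps most likely to fail:

1. Step 6 (proposed new method). Water may attack the ring para carbon of the oxidised phenol (dearomatisation without ring opening), the benzylic hydrogen may be lost without C–C cleavage, the product phenols may be over-oxidised, or the benzylic epimers may not converge. Fallback with known chemistry, the oxidative side-chain dehydrodimerisation of sinapyl units: setting out from 5, pyrrolidine in THF should remove both aryl acetates to give di-tert-butylbis[(E)-3-(4-hydroxy-3,5-dimethoxyphenyl)allyloxy]silane F1. Ag2O in acetone–water should then couple the two phenoxyl radicals intramolecularly at the carbons next to CH2O to give the bis(quinone methide) 8, which adds water (9) and closes as in step 6, returning the route at 10. The cis/trans relationship at the new C–C bond would then not be fixed by a ring fusion made beforehand, so isomers would have to be separated at 10.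

2. Step 4. E/Z isomerisation may reach a photostationary state without cycloaddition, a crossed regioisomer may form, or the aryl acetates may undergo photo-Fries cleavage. Fallback, a covalent template at the acid oxidation level: setting out from 2, esterification with naphthalene-1,8-diol (EDC·HCl, DMAP, CH2Cl2) should give naphthalene-1,8-diyl bis[(E)-4-acetoxy-3,5-dimethoxycinnamate] F2, in which the peri oxygens hold the two alkenes parallel. Irradiation (365 nm, solid film or MeCN) should give the template-bound head-to-head cis cyclobutane diester F3. LiAlH4 in THF at 0 °C should reduce both aryl esters and both aryl acetates to the cis-1,2-bis(hydroxymethyl)-3,4-bis(4-hydroxy-3,5-dimethoxyphenyl)cyclobutane F4. tBu2Si(OTf)2 (1 equiv), 2,6-lutidine, CH2Cl2, −40 °C should bridge the cis primary diol in preference to the flanked phenols and return the route at 7.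

3. Step 7. During desilylation a benzylic C–O bond para to the free phenol may ionise, followed by capture by a liberated primary hydroxyl (ring isomerisation) or by epimerisation. Fallback, a protecting-group detour that switches off quinone methide formation: setting out from 10, Ac2O/pyridine should give the bis(aryl acetate) of the silylene-bridged oxolane F5. HF·pyridine in THF should then give [2,5-bis(4-acetoxy-3,5-dimethoxyphenyl)oxolane-3,4-diyl]dimethanol F6, whose benzylic ethers no longer ionise. K2CO3 in MeOH at 0 °C should remove the aryl acetates and return the route at 11.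

**Further compounds**

F1 | step 6 | di-tert-butylbis[(E)-3-(4-hydroxy-3,5-dimethoxyphenyl)allyloxy]silane | COc1cc(/C=C/CO[Si](OC/C=C/c2cc(OC)c(O)c(OC)c2)(C(C)(C)C)C(C)(C)C)cc(OC)c1O
F2 | step 4 | naphthalene-1,8-diyl bis[(E)-4-acetoxy-3,5-dimethoxycinnamate] | CC(=O)Oc1c(OC)cc(/C=C/C(=O)Oc2cccc3cccc(OC(=O)/C=C/c4cc(OC)c(OC(C)=O)c(OC)c4)c23)cc1OC
F3 | step 4 | naphthalene-1,8-diyl cis-3,4-bis(4-acetoxy-3,5-dimethoxyphenyl)cyclobutane-cis-1,2-dicarboxylate (aryl trans to neighbouring ester) | CC(=O)Oc1c(OC)cc(cc1OC)[C@@H]1[C@H](c2cc(OC)c(OC(C)=O)c(OC)c2)[C@H]2C(=O)Oc3cccc4cccc(OC(=O)[C@@H]12)c34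
F4 | step 4 | cis-1,2-bis(hydroxymethyl)-cis-3,4-bis(4-hydroxy-3,5-dimethoxyphenyl)cyclobutane (aryl trans to neighbouring CH2OH) | COc1cc(cc(OC)c1O)[C@@H]1[C@H](c2cc(OC)c(O)c(OC)c2)[C@@H](CO)[C@H]1CO
F5 | step 7 | cis-fused 8,10-bis(4-acetoxy-3,5-dimethoxyphenyl)-4,4-di-tert-butyl-3,5,9-trioxa-4-silabicyclo[5.3.0]decane | COc1cc([C@H]2O[C@@H](c3cc(OC)c(OC(C)=O)c(OC)c3)[C@@H]3CO[Si](C(C)(C)C)(C(C)(C)C)OC[C@H]23)cc(OC)c1OC(C)=O
F6 | step 7 | [(2R,3S,4R,5S)-2,5-bis(4-acetoxy-3,5-dimethoxyphenyl)oxolane-3,4-diyl]dimethanol | COc1cc([C@H]2O[C@@H](c3cc(OC)c(OC(C)=O)c(OC)c3)[C@H](CO)[C@@H]2CO)cc(OC)c1OC(C)=O
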